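The readings are calculated for substances that don't exist.

**Early readings.** Early on, at 0.208 d, with half of the feed in, Friday's flask already trails Thursday's, with 32% product against 45%. You asked for a quick number and suspected the nucleophile charge, and the later readings back you. Friday still shows 24% electrophile at 3.00 d, while Thursday reaches 100% product by 1.04 d, a time short against the 6.0 d asked. So I start my reckoning from the charge.

| flask | electrophile | nucleophile | protic impurity | remark | time |
|---|---|---|---|---|---|
| Friday's | 0.40 M (fed, over 10 h) | 1.5 equiv | 8 mM | run made earlier |  |
| Thursday's | 0.40 M (fed, over 10 h) | 4.8 equiv | 8 mM | run made earlier |  |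
| teal | 0.40 M (fed, over 10 h) | 1.10 equiv | 8.00 mM |  | 6.0 d |
| amber | 0.40 M (fed, over 10 h) | 2.10 equiv | 8.00 mM |  | 6.0 d |
| blue | 0.40 M (fed, over 10 h) | 4.20 equiv | 8.00 mM |  | 6.0 d |

| run | time / d | electrophile / % | product / % |
|---|---|---|---|
| Friday's | 0.208 | 22 | 32 |
| Friday's | 0.625 | 31 | 69 |
| Friday's | 1.04 | 23 | 72 |
| Friday's | 1.67 | 26 | 76 |
| Friday's | 2.50 | 24 | 77 |
| Friday's | 3.00 | 24 | 78 |
| Thursday's | 0.208 | 6 | 45 |
| Thursday's | 0.625 | 0 | 101 |
| Thursday's | 1.04 | 0 | 100 |
| Thursday's | 1.67 | 0 | 103 |
| Thursday's | 2.50 | 1 | 99 |
| Thursday's | 3.00 | 1 | 98 |

(scatter of a reading: 2 percentage points)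

- the analysis behind the earlier runs scatters by 2 percentage points, standard deviation
- percentages count the whole charge, also what has not yet gone in

- part of the electrophile that has reacted at the end, teal
- part of the electrophile that has reacted at the end, amber
- part of the electrophile that has reacted at the end, blue
- what raising the equivalents of nucleophile from its lowest to its highest value here does to the part of the electrophile that has reacted (changes below 5 percentage points count as none) (it falls / no change / it rises)

**My reckoning.** Net of what the protic impurity can quench, Friday spent 1.90 equiv of nucleophile per product, as read. I take the nearest whole number, two, and suspect the second is lost to released acid. That gives the break-even charge, the equivalents at which the limiting reagent changes from nucleophile to electrophile: 2 plus the impurity's share, or 2.02 equiv. Teal lies below it, so I say 54.0%. Amber clears it, though by just 0.0800 equiv, and blue clears it easily. I expect both to finish near complete, so conversion rises.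

**The forecast.** It gives 55% for teal (51% to 61%), 99% for amber and 100% for blue, with the trend it rises, on the ground that “each electrophile consumes two nucleophile”. Its teal figure stands slightly above mine.

**The result.** Teal gives 60.3%, amber >99.9% and blue 100%, and the trend is: it rises, by 40 percentage points. Teal, 0.920 equiv short of break-even, ends 6.3 points above my figure and 5.3 points above the forecast, and at 6.00 d it holds 0.0507 M of acid set free beside 0.190 M of protonated nucleophile.

    nucleophile + protic impurity → quenched reagent (k = 0.00540 M⁻¹ s⁻¹)
    nucleophile + acid set free ⇌ protonated nucleophile, settled at all times (K = 6100 M⁻¹)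
    electrophile + nucleophile → acid set free + product (k = 2.70 × 10⁻⁴ M⁻¹ s⁻¹)

Blue's charge stands 2.18 equiv over break-even, which is 51.9% of its nucleophile, and 51.9% of that charge is still free at 6.00 d.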